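At early times the violet run already balances: at 4.00 h, target 44.8% and substrate 55.6% add up to 100.4%, so the substrate that has gone appears as target.

| flask | substrate | reagent | temperature | remark | time |
|---|---|---|---|---|---|
| violet | 0.10 M | 0.080 M | 20 °C | run made earlier |  |
| teal | 0.10 M | 0.040 M | 31 °C | run made earlier |  |
| amber | 0.10 M | 0.16 M | 20 °C | run made earlier |  |
| blue | 0.15 M | 0.080 M | 31 °C | run made earlier |  |
| ash | 0.10 M | 0.0800 M (fed, over 8.0 h) | 25 °C | all else is in the flask from the start; the feed brings no volume worth counting | 40 h |
| alder | 0.10 M (fed, over 8.0 h) | 0.0800 M | 25 °C | all else is in the flask from the start; the feed brings no volume worth counting | 40 h |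
| larch | 0.10 M | 0.0800 M (fed, over 8.0 h) |  | the addition at 5 °C, then warmed to 25 °C; the feed brings no volume worth counting | 40 h |
| birch | 0.10 M | 0.0800 M | 25 °C | everything together at the start | 40 h |

| run | time / h | target / % | substrate / % |
|---|---|---|---|
| violet | 4.00 | 44.8 | 55.6 |
| violet | 8.00 | 57.3 | 43.0 |
| violet | 12.0 | 63.5 | 36.6 |
| violet | 15.0 | 66.1 | 33.2 |
| violet | 20.0 | 70.3 | 29.7 |
| violet | 25.0 | 72.6 | 27.6 |
| teal | 5.00 | 36.6 | 63.8 |
| teal | 10.0 | 39.2 | 60.5 |
| teal | 15.0 | 40.2 | 59.9 |
| teal | 20.0 | 39.2 | 60.2 |
| teal | 25.0 | 39.7 | 60.1 |
| teal | 30.0 | 39.4 | 59.8 |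
| amber | 2.50 | 56.6 | 43.7 |
| amber | 4.00 | 67.6 | 32.5 |
| amber | 8.00 | 81.0 | 18.5 |
| amber | 12.0 | 87.4 | 12.4 |
| amber | 20.0 | 92.9 | 7.1 |
| amber | 30.0 | 95.1 | 4.3 |
| blue | 6.00 | 52.3 | 48.0 |
| blue | 12.0 | 53.2 | 46.7 |
| blue | 20.0 | 52.8 | 46.2 |
| blue | 25.0 | 52.6 | 46.5 |
| blue | 30.0 | 52.4 | 46.0 |

(each reading ± 0.3 percentage points)

- the flask with the highest amount of target, in percent of the substrate charged ("all alike" if they lie within 1.5 percentage points) (ash / alder / larch / birch / all alike)
- final target, as a percentage of the substrate charged, in ash
- final target, as a percentage of the substrate charged, in alder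
- final target, as a percentage of the substrate charged, in larch
- final target, as a percentage of the substrate charged, in birch



How much target can a flask hold? Take the loss-free case as the zero of the scale: if each substrate consumes one reagent, and reagent is the limiting reagent, target stops at the stoichiometric ceiling, the reagent charge divided by the substrate charge, which is 80.0% for ash, alder, larch and birch.

Do the readings support one reagent per substrate? Teal, with 0.040 M of reagent on 0.10 M of substrate, has a ceiling of 40.0% and reads 39.4% at 30.0 h.

Blue, with a ceiling of 53.3%, reads 53.2% at 12.0 h and 52.4% at 30.0 h. Is the gap under the ceiling a loss? These two readings lie 0.8 percentage points apart against a scatter of 0.3 points, so one reading does not measure a loss, and I keep a small loss open without giving it a size.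

Does 40 h reach the ceiling? Violet has the same charges at 20 °C and reads 72.6% at 25.0 h, still rising. The new flasks stand warmer, and even larch, after its cold addition, has 32.0 h at 25 °C, longer than violet's run.

So my reckoning puts each flask between 72.6% and 80.0%. With one ceiling for the charges, and ash and alder as mirror images that feed one partner or the other, I expect them within 1.5 points.

The forecast differs. It names ash as highest, with 77.7% for ash, 68% for alder, 73.5% for larch and 75% for birch, on the ground that “keeping reagent dilute wins”.

The flasks give 77.3% for ash, 77.2% for alder, 76.9% for larch and 77.8% for birch, so the verdict is all alike, and alder stands 9.2 points above the forecast.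

    substrate + reagent → target, rate k1*[substrate]^1.5*[reagent] (k = 0.262 /M^1.5/min, Ea = 58.0 kJ/mol)
    target → over-reaction product (k = 1.38 × 10⁻⁶ /min, Ea = 119 kJ/mol)
    (constants at 25 °C)

In alder, the step from substrate and reagent to target ran while substrate arrived into the standing reagent, and half of its turnover was done by 7.21 h. That step ran on after the feed, and at 40.0 h alder stood 2.8 points under its ceiling, with 3.2% of the reagent charge unbound and 0.198% over-reaction product. The same flask as alder with 0.25 M of substrate has a ceiling of 32.0%, and at 40.0 h its reagent stands at 0% and its target at 31.9%.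

The runs are simulated with constants of no real substance, and the scatter is random.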